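The readings were generated by integration on assumed constants; the scatter is artificial.

What stops this flask by 15 d, and how much product stands in it then?

| setting | dusk | winter | spring | flask |
|---|---|---|---|---|
| starting material | 0.046 M | 0.046 M | 0.092 M | 0.046 M |
| partner | 0.022 M | 0.048 M | 0.0322 M | 0.0322 M |
| protic impurity | 0.0138 M | 0.0138 M | 0.0138 M | 0.0138 M |
| free catalyst | 28 µM (in portions, 3) | 28 µM (in portions, 3) | 28 µM (in portions, 3) | 28 µM (in portions, 3) |
| remark | run made earlier; portions every 3.0 min | run made earlier; portions every 3.0 min | run made earlier; portions every 3.0 min | the portions of free catalyst follow each other after 3.0 min, the first at the start |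
| time |  |  |  | 15 d |

| run | time / d | starting material / % | product / % |
|---|---|---|---|
| dusk | 3.00 | 20 | 46 |
| dusk | 6.00 | 21 | 49 |
| dusk | 10.0 | 21 | 47 |
| dusk | 12.0 | 21 | 49 |
| winter | 1.67 | 3 | 71 |
| winter | 4.00 | 2 | 68 |
| winter | 8.00 | 0 | 69 |
| winter | 12.0 | 2 | 73 |
| spring | 1.67 | 74 | 15 |
| spring | 4.00 | 70 | 11 |
| spring | 8.00 | 69 | 13 |
| spring | 12.0 | 67 | 14 |

(each reading ± 2 percentage points)

- at 15 d, what has stopped the reaction, if anything has (all of the starting material has reacted / it is still moving / no working catalyst is left / forward and back rates have come level)
- conversion of starting material at 15 d
- amount of product at 15 d, in percent of the starting material charged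

- the reaction counts as stopped when no species that holds the starting material changes by six tenths of a point or more over the second half of the time

The dusk product levels off near 49%, close to its partner charge of 47.8% of the starting material. The winter product levels off near 69%, close to the charge less the protic impurity. This flask has both limits at 70.0% and 70.0%, so partner and starting material are each a limiting reagent, and it reaches that product if the catalyst lasts.

The spring product stays flat near 0.0122 M, below its partner charge of 0.0322 M, so I read that its catalyst gave out. I take each unit of product to cost catalyst in proportion to the starting material present. With starting material at a mean of 0.0800 M, spring gives a cost reading of 0.0287 M⁻¹.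

This folds into one spending number, the catalyst that the whole possible product costs as a share of the catalyst charged: 0.759 for this flask, where starting material averages 0.0230 M on its way to nothing. That is below one, so I expect the catalyst to outlast the material.

The number holds no time, however, and both reactants vanish together in a slow tail. Taking a second-order rate constant from the winter fall of starting material and running it to 15 d leaves roughly 1.06%, a rough figure, since the winter reading 3% carries a scatter of 2 percentage points. In such a tail the remainder halves when the time doubles, so this flask would lose 1.1 points over the second half of the time, which the stopping rule counts as still moving. I commit to a conversion near 98.9% and, on this rough figure, to a flask still moving.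

The forecast says no working catalyst is left, with conversion 92% and product 62%: “Whether it dies or merely crawls is my least certain call.”

The flask gives all of the starting material has reacted, with conversion 99.9% and product 69.9%.

    starting material + free catalyst ⇌ catalyst intermediate A (K = 9.97 M⁻¹, k = 1180 M⁻¹ min⁻¹)
    partner + catalyst intermediate A → catalyst intermediate B (k = 16400 M⁻¹ min⁻¹)
    catalyst intermediate B → released group + catalyst intermediate C (k = 94.2 min⁻¹)
    catalyst intermediate C → free catalyst + product (k = 12.1 min⁻¹)
    starting material + catalyst intermediate C → spent catalyst (k = 0.338 M⁻¹ min⁻¹)
    starting material + catalyst intermediate B ⇌ idle complex, settled at all times (K = 10.3 M⁻¹)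
    starting material + protic impurity → quenched substrate (k = 0.627 M⁻¹ min⁻¹)

At 15.0 d this flask holds starting material at 0.0722%, down from 0.146% at 7.50 d and less than my 1.06%, with spent catalyst at 61.6% and 38% still able to turn over, against a spending number of 0.759. For the neighbour charged with 0.11 M of starting material the number is 2.87, which puts product near 10.2% as an estimate, and that neighbour stands at 9.72% with free catalyst at 0% and starting material at 77.7%.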